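Read the violet run. It has theta's charge, so its last line stands for theta at the asked time.

| setting | violet | green | grey | zeta | beta | eta | theta |
|---|---|---|---|---|---|---|---|
| D | 0.10 M | 0.10 M | 0.10 M | 0.10 M (in portions, 4, over 30 min) | 0.10 M | 0.10 M (fed, over 30 min) | 0.10 M |
| L | 0.11 M | 0.055 M | 0.22 M | 0.110 M | 0.110 M (fed, over 30 min) | 0.110 M | 0.110 M |
| remark | run made earlier | run made earlier | run made earlier | first portion at the start, last at 30 min | all else is in the flask from the start; the feed brings no volume worth counting | all else is in the flask from the start; the feed brings no volume worth counting | everything together at the start |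
| time |  |  |  | 40 min | 40 min | 40 min | 40 min |

| run | time / min | J / % | Q / % |
|---|---|---|---|
| violet | 2.50 | 2 | 9 |
| violet | 8.00 | 17 | 14 |
| violet | 15.0 | 35 | 17 |
| violet | 20.0 | 45 | 19 |
| violet | 30.0 | 58 | 17 |
| violet | 40.0 | 66 | 15 |
| green | 3.00 | 1 | 5 |
| green | 10.0 | 14 | 12 |
| green | 15.0 | 23 | 9 |
| green | 25.0 | 39 | 8 |
| green | 40.0 | 52 | 6 |
| green | 50.0 | 59 | 4 |
| grey | 3.00 | 7 | 19 |
| grey | 10.0 | 34 | 27 |
| grey | 15.0 | 45 | 29 |
| grey | 25.0 | 60 | 31 |
| grey | 40.0 | 66 | 29 |
| grey | 50.0 | 69 | 31 |

(each reading ± 1.5 percentage points)

* the flask with the highest amount of J, in percent of the D charged ("all alike" if they lie within 1.5 percentage points) (zeta / beta / eta / theta / all alike)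
* final J, as a percentage of the D charged, in zeta
* final J, as a percentage of the D charged, in beta
* final J, as a percentage of the D charged, in eta
* final J, as a percentage of the D charged, in theta

- in percentages every species weighs as the D in it: one J counts as two

Build the flask one process at a time, as my own reckoning. Take the main step by itself, D and L giving Q. That step makes no J, yet violet reads J 66% against Q 15% at 40.0 min.

So add a second step, in which Q takes a further D into J. A J then weighs as two D, and the balance leaves violet with 19.0% of its D. Now go to logarithms. Take the log of charge over D left and divide by the time: this is the D clock, the mean first-order loss of D over a run, read from violet as 0.0415 min⁻¹, a half-life of 16.7 min. The same reckoning gives 0.0217 min⁻¹ for green and 0.0749 min⁻¹ for grey, which reads as an order in L of 0.894. As an approximation, then, treat the loss of D as first order, with the clock following L.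

Then add the rest, whatever slows violet late: its log runs at 0.0511 min⁻¹ up to 20.0 min and at 0.0320 min⁻¹ afterwards, slower. The mean clock already contains this, so carry one rate.

Now age the D. Let each part decay for its own time in the flask, and the clock reckons 39.3% of the D left in zeta and 37.8% in eta. Take violet's Q for both flasks and subtract it, and J reckons at 45.7% in zeta and 47.2% in eta. In beta the D ages from the start, but the L supplied averages 62.5% of its charge. Run beta's clock, therefore, for 25.0 min, which reckons 35.4% of its D left and J at 49.6%. Theta I take from violet, 66%.

The forecast reasoned that “Both steps are first order in D” and gave theta 66%, beta 56%, eta 47% and zeta 46%, its beta being higher than mine.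

The flask gives J of 68.5% in theta, the highest, then 54.5% in beta, 48.6% in eta and 47.3% in zeta.

    D + L → Q (k = 0.390 L mol⁻¹ min⁻¹)
    2 L → X (k = 0.0560 L mol⁻¹ min⁻¹)
    D + Q → J (k = 1.40 L mol⁻¹ min⁻¹)

In theta, Q is made 1.39 times as fast as it is used up at 8.30 min, but 0.767 times as fast at 40.0 min. Theta's Q stands at 17.0% at 20.0 min and 15.2% at 40.0 min, while its J goes from 45.8% to 68.5%. Hold the clock against the flasks: eta holds 37% of its D, against 37.8% reckoned. Beta holds 30%, against 35.4% reckoned. Read theta on to 1.5 h: it holds 3.2% of its D, against the clock's 2.39%.

(The readings are calculated for an exercise, noise included.)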